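The route rests on cutting the side chain between the exo-methylene carbon C13 and the oxygenated carbon C14. The feature exploited is the 2-substituted allylic alcohol unit C16=C13–C14–O that hangs from C9 of ring B: it is the retron of an alkenylchromium addition to an aldehyde. A catalytic asymmetric Nozaki–Hiyama–Kishi coupling joins the enol triflate of 14,15-dinorlabd-7-en-13-one with acetoxyacetaldehyde, forming C13–C14 and setting the remote C14 stereocentre by ligand control in one operation. The triflate comes in three steps from (−)-sclareol, which supplies rings A and B, C5, C9, C10 and the C13 methyl ketone whose methyl group becomes C16.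

Key step: step 4

Assumption: labdane numbering is used (ring A C1–C5/C10, ring B C5–C10, side chain C11–C16 on C9, C17 on C8); 2-oxoethyl acetate is taken as purchasable; the (S)-valinol-derived sulfonamide ligand is taken as the enantiomer that exposes the Si face of the aldehyde, and its mirror image from (R)-valinol would replace it, with nothing else changed, if a model coupling showed the opposite sense.

Step 1
Reactants: 1 (−)-sclareol
Product: 3 8α-hydroxy-14,15-dinorlabdan-13-one, via labdane-8α,13,14,15-tetraol 2 (not isolated)
Conditions: OsO4 (2 mol%), NaIO4 (4 equiv), THF/H2O, 45 °C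
Reagents that add atoms: none
Why: Lemieux–Johnson oxidation, in which catalytic osmylation of the only alkene gives tetraol 2 and periodate then cleaves both the C13–C14 and C14–C15 glycol bonds, so that C13 is unmasked as the methyl ketone while the hindered tertiary 8α-OH and the stereocentres C5, C8, C9 and C10 of sclareol stay untouched.

Step 2
Reactants: 3 8α-hydroxy-14,15-dinorlabdan-13-one
Product: 5 14,15-dinorlabd-7-en-13-one, via 8-iodo-14,15-dinorlabdan-13-one 4 (not isolated)
Conditions: HI (57% aq., 0.3 equiv), benzene, 85 °C
Reagents that add atoms: none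
Why: Acid-mediated E1 dehydration of a tertiary alcohol, in which the C8 cation (reversibly stored as tertiary iodide 4) loses the axial 7α-hydrogen, and under these equilibrating conditions any exocyclic or tetrasubstituted isomer and any cyclic enol ether formed with the C13 ketone should re-enter the same cation and drain to the C7=C8 alkene, where the 1,3-diaxial clash of the C8 and C10 methyl groups is relieved; C9 should keep its configuration because reprotonation comes from the open α face.

Step 3
Reactants: 5 14,15-dinorlabd-7-en-13-one
Product: 7 14,15-dinorlabda-7,13(16)-dien-13-yl trifluoromethanesulfonate, via potassium enolate 6 (not isolated)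
Conditions: KN(SiMe3)2, THF, −78 °C; then PhNTf2, −78 °C to 0 °C
Reagents that add atoms: N-phenylbis(trifluoromethanesulfonimide) O=S(=O)(N(c1ccccc1)S(=O)(=O)C(F)(F)F)C(F)(F)F
Why: Kinetic enolate triflation, in which the bulky amide base removes a proton from the unhindered C16 methyl group and not from C12 at −78 °C, and O-sulfonylation of the terminal enolate 6 fixes the 2-triflyloxy-1-alkene; no stereocentre is formed or touched.

Step 4
Reactants: 7 14,15-dinorlabda-7,13(16)-dien-13-yl trifluoromethanesulfonate; 8 acetoxyacetaldehyde (2-oxoethyl acetate)
Product: 10 (14S)-14-hydroxylabda-7,13(16)-dien-15-yl acetate, via chlorozirconocene alkoxide 9 (not isolated)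
Conditions: CrCl2 (10 mol%), (S)-N-[2-(4-isopropyl-4,5-dihydrooxazol-2-yl)-6-methylphenyl]methanesulfonamide (11 mol%), proton sponge (11 mol%), NiCl2(2,9-dimethyl-1,10-phenanthroline) (2 mol%), Mn powder, Cp2ZrCl2, LiCl, MeCN, rt; then aq. NaHCO3
Reagents that add atoms: none
Why: Zerovalent nickel, formed from the NiCl2 complex by Mn, inserts into the C13–OTf bond, the alkenyl group passes to trivalent chromium, and the alkenylchromium adds to the aldehyde carbonyl of 8 to form the C13–C14 bond, after which Cp2ZrCl2 takes over the alkoxide (9) and Mn returns chromium to the divalent state. The closest known reaction type is the catalytic asymmetric Nozaki–Hiyama–Kishi coupling of 2-substituted alkenyl triflates and iodides with aliphatic aldehydes under chiral oxazoline–sulfonamide control. No ring is closed. The new C14 stereocentre is set by the ligand on chromium alone, which should deliver the alkenyl group to the Si face of the aldehyde and so give the 14S alcohol; the ring stereocentres at C5, C9 and C10 are too remote to exert control. The step needs chemoselectivity for the aldehyde over the acetate and for the C–OTf bond over the trisubstituted C7=C8 alkene, which the low basicity and aldehyde selectivity of alkenylchromium reagents and the inertness of unactivated alkenes toward nickel secure. Any shift of the acetyl group between O15 and O14 is harmless because step 5 acetylates both positions.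

Step 5
Reactants: 10 (14S)-14-hydroxylabda-7,13(16)-dien-15-yl acetate
Product: 11 (14S)-labda-7,13(16)-diene-14,15-diyl diacetate
Conditions: Ac2O, pyridine, DMAP (cat.), CH2Cl2, rt
Reagents that add atoms: acetic anhydride CC(=O)OC(C)=O
Why: Nucleophile-catalysed acetylation of the secondary allylic alcohol, which leaves the C14–O bond intact so the 14S configuration is kept, and on which any acetyl-shifted isomer of 10 converges as well.

Compound list
1 | (−)-sclareol, (13R)-labd-14-ene-8α,13-diol | C=C[C@](C)(O)CC[C@H]1[C@](C)(O)CC[C@H]2C(C)(C)CCC[C@]12C | starting material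
2 | labdane-8α,13,14,15-tetraol (C14 epimers) | OCC(O)[C@](C)(O)CC[C@H]1[C@](C)(O)CC[C@H]2C(C)(C)CCC[C@]12C | intermediate
3 | 8α-hydroxy-14,15-dinorlabdan-13-one | CC(=O)CC[C@H]1[C@](C)(O)CC[C@H]2C(C)(C)CCC[C@]12C | intermediate
4 | 8-iodo-14,15-dinorlabdan-13-one (C8 configuration open) | CC(=O)CC[C@H]1C(C)(I)CC[C@H]2C(C)(C)CCC[C@]12C | intermediate
5 | 14,15-dinorlabd-7-en-13-one | CC(=O)CC[C@H]1C(C)=CC[C@H]2C(C)(C)CCC[C@]12C | intermediate
6 | potassium 14,15-dinorlabda-7,13(16)-dien-13-olate | [K+].C=C([O-])CC[C@H]1C(C)=CC[C@H]2C(C)(C)CCC[C@]12C | intermediate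
7 | 14,15-dinorlabda-7,13(16)-dien-13-yl trifluoromethanesulfonate | C=C(OS(=O)(=O)C(F)(F)F)CC[C@H]1C(C)=CC[C@H]2C(C)(C)CCC[C@]12C | intermediate
8 | acetoxyacetaldehyde (2-oxoethyl acetate) | CC(=O)OCC=O | starting material
9 | chlorozirconocene (14S)-15-acetoxylabda-7,13(16)-dien-14-olate | C=C(CC[C@H]1C(C)=CC[C@H]2C(C)(C)CCC[C@]12C)[C@@H](COC(C)=O)[O-].[Zr+4].[Cl-].c1cc[cH-]c1.c1cc[cH-]c1 | intermediate
10 | (14S)-14-hydroxylabda-7,13(16)-dien-15-yl acetate | C=C(CC[C@H]1C(C)=CC[C@H]2C(C)(C)CCC[C@]12C)[C@@H](COC(C)=O)O | intermediate
11 | (14S)-labda-7,13(16)-diene-14,15-diyl diacetate | C=C(CC[C@H]1C(C)=CC[C@H]2C(C)(C)CCC[C@]12C)[C@@H](COC(C)=O)OC(C)=O | target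

Total step count: 5. Longest linear sequence: 5 steps, from 1 to 11.

Steps most likely to fail

Step 4. The risk is poor or reversed facial selectivity at C14, since the substrate offers no bias, together with self-condensation of the α-acetoxy aldehyde under the basic additive. The fallback sets out from 7 (with 8) and comes back at 10. A ligand-free coupling (CrCl2, catalytic NiCl2, DMF, rt) should give the C14-epimeric 14-hydroxylabda-7,13(16)-dien-15-yl acetates F1. Dess–Martin oxidation should give 15-acetoxylabda-7,13(16)-dien-14-one F2. Corey–Bakshi–Shibata reduction with (S)-2-methyl-CBS-oxazaborolidine and catecholborane at −78 °C, with the 2-substituted alkenyl group acting as the large substituent, should return the 14S alcohol 10. The stereocentre is then set by reagent-controlled ketone reduction, not in the bond-forming event.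

Step 2. The risk is loss of regiocontrol in the elimination (exocyclic or tetrasubstituted alkene) and capture of the C8 cation by the ketone, at oxygen to a cyclic enol ether or at the enol carbon to a tricyclic ketone. The fallback sets out from 3 and comes back at 5, and avoids the cation altogether. SOCl2/pyridine in CH2Cl2 at −78 °C should eliminate the equatorial chlorosulfite, which has no anti-periplanar ring hydrogen, mainly toward the methyl group to give 14,15-dinorlabd-8(17)-en-13-one F3. RuHCl(CO)(PPh3)3 in toluene at 80 °C should then move the double bond by hydride addition and β-hydride elimination into the less hindered C7 position.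

Step 3. The risk is enolisation toward C12, which would give internal enol triflates that are hard to separate. The fallback sets out from 5 and comes back at 10. Condensation with 2,4,6-triisopropylbenzenesulfonyl hydrazide should give 14,15-dinorlabd-7-en-13-one 2,4,6-triisopropylbenzenesulfonylhydrazone F4. n-BuLi (2.2 equiv, THF/TMEDA, −78 °C to 0 °C) should fragment it in a Shapiro reaction on the methyl side to 13-lithio-14,15-dinorlabda-7,13(16)-diene F5. Iodine should convert this to 13-iodo-14,15-dinorlabda-7,13(16)-diene F6, which takes the place of 7 under the conditions of step 4.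

Further compounds
F1 | step 4 | 14-hydroxylabda-7,13(16)-dien-15-yl acetate (C14 epimers) | C=C(CC[C@H]1C(C)=CC[C@H]2C(C)(C)CCC[C@]12C)C(COC(C)=O)O
F2 | step 4 | 15-acetoxylabda-7,13(16)-dien-14-one | C=C(CC[C@H]1C(C)=CC[C@H]2C(C)(C)CCC[C@]12C)C(=O)COC(C)=O
F3 | step 2 | 14,15-dinorlabd-8(17)-en-13-one | CC(=O)CC[C@H]1C(=C)CC[C@H]2C(C)(C)CCC[C@]12C
F4 | step 3 | 14,15-dinorlabd-7-en-13-one 2,4,6-triisopropylbenzenesulfonylhydrazone | CC(CC[C@H]1C(C)=CC[C@H]2C(C)(C)CCC[C@]12C)=NNS(=O)(=O)c1c(C(C)C)cc(C(C)C)cc1C(C)C
F5 | step 3 | 13-lithio-14,15-dinorlabda-7,13(16)-diene | [Li]C(=C)CC[C@H]1C(C)=CC[C@H]2C(C)(C)CCC[C@]12C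
F6 | step 3 | 13-iodo-14,15-dinorlabda-7,13(16)-diene | C=C(I)CC[C@H]1C(C)=CC[C@H]2C(C)(C)CCC[C@]12C
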